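**Target:** CNP0323983.1, (3R,3'S,4'R)-all-E-7,8,7',8'-tetradehydro-β,β-carotene-3,3',4'-triol (carotenoid numbering; primed locants on the diol ring, ring B).

**Retrosynthetic overview**
1. The last bond is C8'–C9': Sonogashira coupling of the ring B ethynyl cis-diol (C11) with a ring A C29 heptaenyl iodide that carries iodine at C9'.
2. Feature the strategy rests on: ring B has a cis C3'/C4' diol whose C4'–O is allylic to the tetrasubstituted C5'=C6' alkene, itself conjugated to C7'≡C8'. A 1,3 oxygen shift relates this to a C6' tertiary propargylic alcohol, and a C3' tert-butyl carbonate returns oxygen to C4' as a temporary five-membered carbonate.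
3. The iodide comes from a C25 aldehyde plus a C4 iodo phosphonate (Horner–Wadsworth–Emmons, C11'=C12'); the C25 aldehyde comes from a ring A C15 phosphonium salt plus the C10 dialdehyde (Wittig, C11=C12).
4. Ring A: an enol triflate made from the same hydroxy enone as ring B (conjugate reduction, then triflation) is coupled with (E)-3-methylpent-2-en-4-yn-1-ol (Sonogashira, C6–C7).
5. Ring order: both cyclohexene rings come preformed from 4-oxoisophorone (C3 and C3' set in step 1). The only ring closed is the temporary carbonate in step 4, opened again in step 5.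

Key step: step 4

Assumption: the (S,S)-TsDPEN ruthenium catalyst is taken to reduce 1 in the sense known for aryl ketones, with the ring alkene in the place of the aryl group; if the sense proves opposite, the mirror-image catalyst is used.

**Step 1**
Reactants: 1 4-oxoisophorone (2,6,6-trimethylcyclohex-2-ene-1,4-dione)
Product: 2 (4S)-4-hydroxy-2,6,6-trimethylcyclohex-2-en-1-one
Conditions: RuCl[(S,S)-TsDPEN](p-cymene) (0.5 mol%), KOtBu (1 mol%), i-PrOH, rt
Reagents that add atoms: none
Why: Noyori-type asymmetric transfer hydrogenation should reduce only the unhindered C4 carbonyl (C1 is shielded by the gem-dimethyl carbon and the C2 methyl, and outer-sphere hydride transfer leaves the alkene alone), and the chiral diamine ligand sets the carbinol centre as S.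

**Step 2**
Reactants: 2 (4S)-4-hydroxy-2,6,6-trimethylcyclohex-2-en-1-one; 3 trimethylsilylacetylene
Product: 5 (4S)-2,6,6-trimethyl-1-[(trimethylsilyl)ethynyl]cyclohex-2-ene-1,4-diol (both C1 epimers), via lithium (trimethylsilyl)acetylide 4 (not isolated)
Conditions: 3 (3.3 equiv), n-BuLi (3.1 equiv), THF, −78 °C; add 2, −78 → 0 °C; aq. NH4Cl
Reagents that add atoms: none
Why: 1,2-addition of a lithium acetylide to the hindered enone carbonyl follows conversion of the C4 hydroxyl to its alkoxide by the first equivalent; the configuration of the new tertiary carbinol does not matter because that centre is ionised in step 4, and C4 is untouched.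

**Step 3**
Reactants: 5 (4S)-2,6,6-trimethyl-1-[(trimethylsilyl)ethynyl]cyclohex-2-ene-1,4-diol; 6 di-tert-butyl dicarbonate
Product: 7 tert-butyl (1S)-4-hydroxy-3,5,5-trimethyl-4-[(trimethylsilyl)ethynyl]cyclohex-2-en-1-yl carbonate (both C4 epimers)
Conditions: 6 (1.1 equiv), DMAP (0.1 equiv), CH2Cl2, 0 °C → rt
Reagents that add atoms: none
Why: DMAP-catalysed tert-butoxycarbonylation should occur only at the secondary allylic hydroxyl, since the tertiary hydroxyl is buried between the gem-dimethyl carbon, the methyl-bearing alkene carbon and the alkyne.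

**Step 4**
Reactants: 7 tert-butyl (1S)-4-hydroxy-3,5,5-trimethyl-4-[(trimethylsilyl)ethynyl]cyclohex-2-en-1-yl carbonate
Product: 8 (3aS,7aR)-5,5,7-trimethyl-6-[(trimethylsilyl)ethynyl]-3a,4,5,7a-tetrahydro-1,3-benzodioxol-2-one (cis-fused cyclic carbonate of the C3'/C4' diol)
Conditions: BF3·OEt2 (0.3 equiv), 4 Å MS, CH2Cl2, −78 → −30 °C; Et3N quench
Reagents that add atoms: none
Why: BF3 ionises the doubly activated (allylic and propargylic) tertiary C6'–OH to a cation spread over C6', C4' and C8', and the carbonyl oxygen of the C3' tert-butyl carbonate adds to C4' to give a 2-tert-butoxy-1,3-dioxolan-2-ylium ion that sheds isobutene and leaves the cyclic carbonate. The closest known reaction types are the capture of carbocations by neighbouring tert-butyl carbonates (Lewis-acid epoxide opening, halocarbonate cyclisation, acyloxonium-type anchimeric assistance) and the acid-mediated 1,3-transposition (SN1') of tertiary allylic alcohols. The only ring closed is the temporary five-membered carbonate, formed in a 5-exo-trig mode onto the C4' end of the allyl cation. The new C4' stereocentre is controlled by C3': a trans fusion of the dioxolanone to the cyclohexene is too strained to form, so the (3'S) oxygen brings the C4' oxygen to its own face and gives (4'R). The step needs capture at C4' and not at C6' or C8', ionisation at C6' and not at the secondary C3' allylic carbonate, and no Meyer–Schuster or elimination pathway; the three-atom tether reaches only C4', the tertiary doubly stabilised C6' site should ionise far faster than the secondary carbonate, and sieves at low temperature keep water away from C8'.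

**Step 5**
Reactants: 8 (3aS,7aR)-5,5,7-trimethyl-6-[(trimethylsilyl)ethynyl]-3a,4,5,7a-tetrahydro-1,3-benzodioxol-2-one
Product: 9 (1S,2R)-4-ethynyl-3,5,5-trimethylcyclohex-3-ene-1,2-diol
Conditions: K2CO3 (0.3 equiv), MeOH, 0 °C → rt
Reagents that add atoms: none
Why: Base-catalysed methanolysis cleaves the cyclic carbonate by transesterification and the alkynyl C–Si bond by protodesilylation without breaking either C–O bond of the diol, so C3' and C4' keep their configuration.

**Step 6**
Reactants: 2 (4S)-4-hydroxy-2,6,6-trimethylcyclohex-2-en-1-one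
Product: 10 (4S)-2,6,6-trimethyl-4-[(triethylsilyl)oxy]cyclohex-2-en-1-one
Conditions: Et3SiCl (1.2 equiv), imidazole (2 equiv), CH2Cl2, 0 °C
Reagents that add atoms: chlorotriethylsilane, CC[Si](CC)(CC)Cl
Why: Standard silylation of a secondary alcohol gives an ether that should survive hydride, triflation and cross-coupling but come off in acidic methanol in step 9.

**Step 7**
Reactants: 10 (4S)-2,6,6-trimethyl-4-[(triethylsilyl)oxy]cyclohex-2-en-1-one
Product: 12 (4R)-2,6,6-trimethyl-4-[(triethylsilyl)oxy]cyclohex-1-en-1-yl trifluoromethanesulfonate, via lithium enolate 11 (not isolated)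
Conditions: Li[HB(s-Bu)3] (L-Selectride, 1.1 equiv), THF, −78 °C; then PhNTf2 (1.2 equiv), −78 °C → rt; aq. NH4Cl
Reagents that add atoms: N-phenylbis(trifluoromethanesulfonimide), O=S(=O)(N(c1ccccc1)S(=O)(=O)C(F)(F)F)C(F)(F)F
Why: Conjugate hydride reduction of a β-unsubstituted cyclohexenone whose carbonyl is too hindered for 1,2-attack, followed by O-sulfonylation of the regiodefined enolate, should give the tetrasubstituted enol triflate directly; the silyloxy-bearing centre is not touched (its descriptor changes from S to R only through the CIP priorities).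

**Step 8**
Reactants: 12 (4R)-2,6,6-trimethyl-4-[(triethylsilyl)oxy]cyclohex-1-en-1-yl trifluoromethanesulfonate; 13 (2E)-3-methylpent-2-en-4-yn-1-ol
Product: 14 (2E)-3-methyl-5-[(4R)-2,6,6-trimethyl-4-[(triethylsilyl)oxy]cyclohex-1-en-1-yl]pent-2-en-4-yn-1-ol
Conditions: Pd(PPh3)4 (5 mol%), CuI (10 mol%), Et3N (3 equiv), DMF, rt → 50 °C
Reagents that add atoms: none
Why: Sonogashira coupling of an enol triflate with a terminal enyne forms the C6–C7 bond, and the 9E geometry is carried over unchanged from the commercial enynol.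

**Step 9**
Reactants: 14 (2E)-3-methyl-5-[(4R)-2,6,6-trimethyl-4-[(triethylsilyl)oxy]cyclohex-1-en-1-yl]pent-2-en-4-yn-1-ol
Product: 15 [(2E)-5-[(4R)-4-hydroxy-2,6,6-trimethylcyclohex-1-en-1-yl]-3-methylpent-2-en-4-yn-1-yl]triphenylphosphonium bromide
Conditions: PPh3·HBr (1.2 equiv), MeOH, 0 °C → rt
Reagents that add atoms: triphenylphosphine hydrobromide, Br.P(c1ccccc1)(c1ccccc1)c1ccccc1
Why: Acid-promoted substitution of the primary allylic alcohol by triphenylphosphine (the usual entry to carotenoid Wittig salts) should give the phosphonium salt while the same acidic methanol solvolyses the triethylsilyl ether; the secondary ring hydroxyl does not ionise.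

**Step 10**
Reactants: 15 [(2E)-5-[(4R)-4-hydroxy-2,6,6-trimethylcyclohex-1-en-1-yl]-3-methylpent-2-en-4-yn-1-yl]triphenylphosphonium bromide; 16 (2E,4E,6E)-2,7-dimethylocta-2,4,6-trienedial
Product: 18 (2E,4E,6E,8E,10E)-13-[(4R)-4-hydroxy-2,6,6-trimethylcyclohex-1-en-1-yl]-2,7,11-trimethyltrideca-2,4,6,8,10-pentaen-12-ynal, via phosphonium ylide 17 (not isolated)
Conditions: 16 (2.5 equiv), NaOMe (1.1 equiv), MeOH/CH2Cl2, 0 °C → rt; then heptane/EtOAc, 60 °C, dark
Reagents that add atoms: none
Why: Wittig olefination of one aldehyde of the symmetrical dialdehyde (used in excess to suppress double olefination) forms C11=C12, and the congested 11Z isomer expected beside 11E should revert to E on gentle warming, under which the unhindered 9E enyne bond should hold.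

**Step 11**
Reactants: 19 but-2-yn-1-ol
Product: 21 (2E)-3-iodobut-2-en-1-ol, via alkenylzirconocene chloride 20 (not isolated)
Conditions: Cp2Zr(H)Cl (2.3 equiv), THF, rt → 40 °C; I2 (1.2 equiv), 0 °C; 1 M HCl
Reagents that add atoms: iodine, II
Why: Hydrozirconation with the Schwartz reagent is a syn addition that, after equilibration with a slight excess of reagent, should place zirconium on the methyl-bearing alkyne carbon remote from oxygen, and iodinolysis of the C–Zr bond with retention gives the E iodide.

**Step 12**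
Reactants: 21 (2E)-3-iodobut-2-en-1-ol
Product: 22 (2E)-1-bromo-3-iodobut-2-ene
Conditions: PBr3 (0.4 equiv), Et2O, 0 °C
Reagents that add atoms: phosphorus tribromide, BrP(Br)Br
Why: SN2 displacement of the primary allylic alcohol through its phosphite ester should give the bromide without touching the vinyl iodide or its geometry.

**Step 13**
Reactants: 22 (2E)-1-bromo-3-iodobut-2-ene
Product: 23 diethyl [(2E)-3-iodobut-2-en-1-yl]phosphonate
Conditions: P(OEt)3 (1.5 equiv), neat, 100 °C
Reagents that add atoms: triethyl phosphite, CCOP(OCC)OCC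
Why: Michaelis–Arbuzov reaction at the allylic bromide; the vinyl iodide is inert to the phosphite without a transition metal.

**Step 14**
Reactants: 18 C25 hydroxy aldehyde; 23 diethyl [(2E)-3-iodobut-2-en-1-yl]phosphonate
Product: 25 (1R)-4-[(3E,5E,7E,9E,11E,13E,15E)-16-iodo-3,7,12-trimethylheptadeca-3,5,7,9,11,13,15-heptaen-1-yn-1-yl]-3,5,5-trimethylcyclohex-3-en-1-ol, via sodium phosphonate carbanion 24 (not isolated)
Conditions: 23 (2.5 equiv), NaN(SiMe3)2 (2.4 equiv), THF, −78 °C; add 18, −78 → 0 °C; aq. NH4Cl
Reagents that add atoms: none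
Why: Horner–Wadsworth–Emmons olefination with an allylic phosphonate anion reacts at its α-carbon and should give the new C11'=C12' bond as the E isomer, the C9'=C10' iodoalkene geometry being carried over from 23 and the free ring hydroxyl being tolerated by the excess of anion.

**Step 15**
Reactants: 25 ring A C29 heptaenyl iodide; 9 (1S,2R)-4-ethynyl-3,5,5-trimethylcyclohex-3-ene-1,2-diol
Product: 26 (3R,3'S,4'R)-all-E-7,8,7',8'-tetradehydro-β,β-carotene-3,3',4'-triol (CNP0323983.1)
Conditions: Pd(PPh3)4 (5 mol%), CuI (10 mol%), i-Pr2NH (3 equiv), THF, rt, argon, dark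
Reagents that add atoms: none
Why: Sonogashira coupling of an alkenyl iodide with a terminal alkyne should form C8'–C9' at room temperature with retention of the C9'=C10' geometry and tolerate the three free hydroxyl groups, so no protecting group has to be removed from the finished carotenoid.

**Compound list**
1 | 4-oxoisophorone (2,6,6-trimethylcyclohex-2-ene-1,4-dione) | CC1=CC(=O)CC(C)(C)C1=O | starting material
2 | (4S)-4-hydroxy-2,6,6-trimethylcyclohex-2-en-1-one | CC1=C[C@@H](O)CC(C)(C)C1=O | intermediate
3 | trimethylsilylacetylene | C[Si](C)(C)C#C | starting material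
4 | lithium (trimethylsilyl)acetylide | C[Si](C)(C)C#C[Li] | intermediate (not isolated)
5 | (4S)-2,6,6-trimethyl-1-[(trimethylsilyl)ethynyl]cyclohex-2-ene-1,4-diol (both C1 epimers) | C[Si](C)(C)C#CC1(O)C(C)=C[C@@H](O)CC1(C)C | intermediate
6 | di-tert-butyl dicarbonate | CC(C)(C)OC(=O)OC(=O)OC(C)(C)C | starting material
7 | tert-butyl (1S)-4-hydroxy-3,5,5-trimethyl-4-[(trimethylsilyl)ethynyl]cyclohex-2-en-1-yl carbonate (both C4 epimers) | C[Si](C)(C)C#CC1(O)C(C)=C[C@@H](OC(=O)OC(C)(C)C)CC1(C)C | intermediate
8 | (3aS,7aR)-5,5,7-trimethyl-6-[(trimethylsilyl)ethynyl]-3a,4,5,7a-tetrahydro-1,3-benzodioxol-2-one | C[Si](C)(C)C#CC1=C(C)[C@@H](O2)[C@@H](OC2=O)CC1(C)C | intermediate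
9 | (1S,2R)-4-ethynyl-3,5,5-trimethylcyclohex-3-ene-1,2-diol | C#CC1=C(C)[C@@H](O)[C@@H](O)CC1(C)C | intermediate
10 | (4S)-2,6,6-trimethyl-4-[(triethylsilyl)oxy]cyclohex-2-en-1-one | CC1=C[C@@H](O[Si](CC)(CC)CC)CC(C)(C)C1=O | intermediate
11 | lithium (4R)-2,6,6-trimethyl-4-[(triethylsilyl)oxy]cyclohex-1-en-1-olate | CC1=C([O-])C(C)(C)C[C@H](O[Si](CC)(CC)CC)C1.[Li+] | intermediate (not isolated)
12 | (4R)-2,6,6-trimethyl-4-[(triethylsilyl)oxy]cyclohex-1-en-1-yl trifluoromethanesulfonate | CC1=C(OS(=O)(=O)C(F)(F)F)C(C)(C)C[C@H](O[Si](CC)(CC)CC)C1 | intermediate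
13 | (2E)-3-methylpent-2-en-4-yn-1-ol | C#C/C(C)=C/CO | starting material
14 | (2E)-3-methyl-5-[(4R)-2,6,6-trimethyl-4-[(triethylsilyl)oxy]cyclohex-1-en-1-yl]pent-2-en-4-yn-1-ol | CC1=C(C#C/C(C)=C/CO)C(C)(C)C[C@H](O[Si](CC)(CC)CC)C1 | intermediate
15 | [(2E)-5-[(4R)-4-hydroxy-2,6,6-trimethylcyclohex-1-en-1-yl]-3-methylpent-2-en-4-yn-1-yl]triphenylphosphonium bromide | CC1=C(C#C/C(C)=C/C[P+](c2ccccc2)(c2ccccc2)c2ccccc2)C(C)(C)C[C@H](O)C1.[Br-] | intermediate
16 | (2E,4E,6E)-2,7-dimethylocta-2,4,6-trienedial | O=C/C(C)=C/C=C/C=C(C)/C=O | starting material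
17 | triphenylphosphonium ylide of 15 | CC1=C(C#C/C(C)=C/C=P(c2ccccc2)(c2ccccc2)c2ccccc2)C(C)(C)C[C@H](O)C1 | intermediate (not isolated)
18 | (2E,4E,6E,8E,10E)-13-[(4R)-4-hydroxy-2,6,6-trimethylcyclohex-1-en-1-yl]-2,7,11-trimethyltrideca-2,4,6,8,10-pentaen-12-ynal | CC1=C(C#C/C(C)=C/C=C/C(C)=C/C=C/C=C(C)/C=O)C(C)(C)C[C@H](O)C1 | intermediate
19 | but-2-yn-1-ol | CC#CCO | starting material
20 | (E)-alkenylzirconocene chloride of the zirconium alkoxide, Cp2Zr(Cl)–C(CH3)=CH–CH2–O–Zr(Cl)Cp2 (cyclopentadienyl rings written σ-bound) | C/C(=C\CO[Zr](Cl)(C1C=CC=C1)C1C=CC=C1)[Zr](Cl)(C1C=CC=C1)C1C=CC=C1 | intermediate (not isolated)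
21 | (2E)-3-iodobut-2-en-1-ol | C/C(I)=C\CO | intermediate
22 | (2E)-1-bromo-3-iodobut-2-ene | C/C(I)=C\CBr | intermediate
23 | diethyl [(2E)-3-iodobut-2-en-1-yl]phosphonate | CCOP(=O)(OCC)C/C=C(\C)I | intermediate
24 | sodium salt of the α-carbanion of 23 | CCOP(=O)(OCC)[CH-]/C=C(\C)I.[Na+] | intermediate (not isolated)
25 | (1R)-4-[(3E,5E,7E,9E,11E,13E,15E)-16-iodo-3,7,12-trimethylheptadeca-3,5,7,9,11,13,15-heptaen-1-yn-1-yl]-3,5,5-trimethylcyclohex-3-en-1-ol | CC1=C(C#C/C(C)=C/C=C/C(C)=C/C=C/C=C(C)/C=C/C=C(\C)I)C(C)(C)C[C@H](O)C1 | intermediate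
26 | (3R,3'S,4'R)-all-E-7,8,7',8'-tetradehydro-β,β-carotene-3,3',4'-triol (CNP0323983.1) | CC1=C(C#C/C(C)=C/C=C/C(C)=C/C=C/C=C(C)/C=C/C=C(\C)C#CC2=C(C)[C@@H](O)[C@@H](O)CC2(C)C)C(C)(C)C[C@H](O)C1 | target

**Total step count:** 15
**Longest linear sequence:** 8 steps (steps 1, 6, 7, 8, 9, 10, 14, 15)

**Steps most likely to fail**

Step 4. The ionised C6' centre may be diverted by traces of water adding at C8' (Meyer–Schuster rearrangement) or by proton loss to a cross-conjugated triene. The Lewis acid may also strip the tert-butyl group from the carbonate before the C6' hydroxyl leaves, so that no oxygen is delivered to C4'. The fallback brings oxygen to C4' by oxidative transposition and hydride reduction instead of cation capture; it sets out from 5 and comes back at 9. Silylation of the secondary hydroxyl of 5 (t-BuMe2SiCl, imidazole, DMF) should give the tert-butyldimethylsilyl ether F1. Babler–Dauben oxidative 1,3-transposition of the tertiary allylic alcohol with pyridinium chlorochromate (C5H5NH)[CrO3Cl] in CH2Cl2 should give the C4' enynone F2. Reduction with Li[HB(s-Bu)3] in THF at −78 °C, where the bulky hydride is expected to approach anti to the neighbouring silyloxy group, should give the cis silyloxy alcohol F3; any trans epimer would be removed by chromatography. Bu4NF in THF then removes both silyl groups and gives 9.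

Step 15. E/Z isomerisation or decomposition of the heptaenyl iodide in the presence of palladium, copper and amine, and oxidative homocoupling of the terminal alkyne, may outrun the cross-coupling. The fallback makes the alkyne–alkene bond on small molecules and closes the carotenoid by a C11'=C12' Wittig reaction; it sets out from 8, uses 21 and 18, and comes back at 26. Buffered desilylation of 8 (Bu4NF, AcOH, THF, 0 °C) should give the ethynyl cyclic carbonate F4 with the carbonate intact. Sonogashira coupling of F4 with 21 (Pd(PPh3)4, CuI, Et3N, THF, rt) should give the ring B C15 allylic alcohol F5. PPh3·HBr in CH2Cl2/MeOH should convert it to the phosphonium bromide F6. Wittig reaction of F6 with aldehyde 18 (NaOMe, MeOH/CH2Cl2, then gentle warming to revert any 11'Z isomer) should give 26, the excess methoxide removing the carbonate in the same operation.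

Step 7. Hydride delivery to the β-carbon next to the silyloxy group may be slow or partly diverted to the carbonyl, and O-sulfonylation of the hindered tetrasubstituted enolate may lag behind its protonation on work-up. The fallback separates alkene saturation from enolate formation; it sets out from 10 and comes back at 12. Hydrogenation (H2, Pd/C, EtOAc) should give the saturated ketone F7 as a mixture of C6 epimers, which does not matter because only the C6 side can enolise. KN(SiMe3)2 in THF at −78 °C followed by PhNTf2 should then give 12.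

**Further compounds**
F1 | step 4 | (4S)-4-[(tert-butyldimethylsilyl)oxy]-2,6,6-trimethyl-1-[(trimethylsilyl)ethynyl]cyclohex-2-en-1-ol (both C1 epimers) | C[Si](C)(C)C#CC1(O)C(C)=C[C@@H](O[Si](C)(C)C(C)(C)C)CC1(C)C
F2 | step 4 | (6S)-6-[(tert-butyldimethylsilyl)oxy]-2,4,4-trimethyl-3-[(trimethylsilyl)ethynyl]cyclohex-2-en-1-one | C[Si](C)(C)C#CC1=C(C)C(=O)[C@@H](O[Si](C)(C)C(C)(C)C)CC1(C)C
F3 | step 4 | (1R,6S)-6-[(tert-butyldimethylsilyl)oxy]-2,4,4-trimethyl-3-[(trimethylsilyl)ethynyl]cyclohex-2-en-1-ol | C[Si](C)(C)C#CC1=C(C)[C@@H](O)[C@@H](O[Si](C)(C)C(C)(C)C)CC1(C)C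
F4 | step 15 | (3aS,7aR)-6-ethynyl-5,5,7-trimethyl-3a,4,5,7a-tetrahydro-1,3-benzodioxol-2-one | C#CC1=C(C)[C@@H](O2)[C@@H](OC2=O)CC1(C)C
F5 | step 15 | (3aS,7aR)-6-[(3E)-5-hydroxy-3-methylpent-3-en-1-yn-1-yl]-5,5,7-trimethyl-3a,4,5,7a-tetrahydro-1,3-benzodioxol-2-one | OC/C=C(\C)C#CC1=C(C)[C@@H](O2)[C@@H](OC2=O)CC1(C)C
F6 | step 15 | [(2E)-3-methyl-5-[(3aS,7aR)-5,5,7-trimethyl-2-oxo-3a,4,5,7a-tetrahydro-1,3-benzodioxol-6-yl]pent-2-en-4-yn-1-yl]triphenylphosphonium bromide | C/C(C#CC1=C(C)[C@@H](O2)[C@@H](OC2=O)CC1(C)C)=C\C[P+](c1ccccc1)(c1ccccc1)c1ccccc1.[Br-]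
F7 | step 7 | (4R)-2,2,6-trimethyl-4-[(triethylsilyl)oxy]cyclohexan-1-one (both C6 epimers) | CC1C[C@@H](O[Si](CC)(CC)CC)CC(C)(C)C1=O
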